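(Its constants were drawn at random within sensible limits; what happens was integrated by code.)

A process chemist and her colleague from extraction disagree about how much target survives in this flask.

substrate 0.010 M; reagent in the second phase 0.0400 M; time 12 s; volume of the second phase over the first 1.0

* amount of target and product in the second phase together at 12 s, in percent of the substrate charged
* the change that raises the amount of target and product in the second phase together at 12 s, in percent of the substrate charged most ("none" if none brings more than 2 percentage points) (Saturday's / Monday's / Sunday's / none)
* amount of target and product in the second phase together at 12 s, in percent of the substrate charged, after Sunday's

- what is said of target includes product in the second phase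
- in the second phase: reagent in the second phase, product in the second phase; everything else is in the first
- charges count per volume of the first phase; a concentration in a rate is the amount of a species over the volume of its own phase; every rate counts per litre of the first phase
- run time (flask): 12 s

    reagent in the reaction phase ⇌ reagent in the second phase, rate k1*([reagent in the reaction phase] - [reagent in the second phase]/K1) per volume of the first phase (K1 = 0.823, k1 = 1.37 s⁻¹)
    substrate + reagent in the reaction phase → target (k2 = 29.9 M⁻¹ s⁻¹)
    target ⇌ product in the second phase, rate k3*([target] - [product in the second phase]/K3) per volume of the first phase (K3 = 2.10, k3 = 0.191 s⁻¹)
    target → decomposed product (k4 = 0.0999 s⁻¹)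
    substrate ⇌ dormant form (K5 = 1.76, k5 = 0.809 s⁻¹)
    reagent in the reaction phase + target → over-reaction product (k6 = 2.88 M⁻¹ s⁻¹)
    target ⇌ isomer of the product (K7 = 19, k7 = 0.0286 s⁻¹)

They agree on the reagent. It exchanges between the phases with a half-life of 0.228 s, much shorter than the run, so I hold [reagent in the reaction phase] at its partition value with half the substrate spent, 0.0192 M. Each step is then pseudo-first-order. Target in the reaction phase is lost to decomposition, over-reaction and isomer with a loss constant of 0.184 s⁻¹, and the isomer's return makes no difference.

The extraction colleague says target shares between the phases at once, so the loss constant shrinks by the reaction-phase share. That view belongs to a flask whose transfer coefficient far exceeds the loss constant, and here they are level, 0.191 s⁻¹ against 0.184 s⁻¹. The chemist says fresh target runs a race: it escapes or is lost, and what escapes stays safe. Her view ignores the return constant, 0.0910 s⁻¹.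

My own reckoning joins the two ends. At the late end, a store behind a losing compartment empties at about the tail constant, loss times return over the sum of loss, entry and return: 0.0359 s⁻¹. At the early end, fresh target fades with a fast constant, 0.430 s⁻¹, and 62.5% of it reaches the tail. The same rule serves the substrate, with the dormant form as store and reaction as loss, 0.574 s⁻¹. The charge then feeds out with 0.143 s⁻¹, after 27.7% has reacted at once.

Passing that feed through the survival curve gives 42.0%. On the same feed, the race gives 44.4% and sharing gives 52.0%.

Saturday's change doubles the target's transfer coefficient, which raises the tail constant to 0.0447 s⁻¹, but 78.9% now reaches the tail, and the yield comes to 47.1%. I expect no gain from Monday's, which doubles the reagent charged and lifts the loss constant to 0.247 s⁻¹. I expect none from Sunday's either, which doubles the reagent's transfer coefficient, since the exchange half-life 0.228 s is already much shorter than the run.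

The forecast gives 42% (from 38% to 46%), Saturday's as the best change and 42.5% after Sunday's (from 38.5% to 47%), holding that “the yield is set by how fast target escapes into the protective second phase compared with its decomposition, isomerisation and over-reaction”.

The flask gives 42.2%, which stands nearer the race than sharing. Saturday's is best at 5.1 percentage points, Monday's brings −5.9 points, Sunday's brings −0.15 points, and the yield after Sunday's is 42.0%.

Now read the same flask at 50 s, with the same constants and a later time. The fast part of the curve has faded, and the tail constant 0.0359 s⁻¹ carries what is left, so the reckoning gives 12.9%. That neighbouring reading gives 12.6%, of which 9.77% is product in the second phase, while decomposed product stands at 49.7%.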